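**Plan**

1. Retrosynthetic cuts: the C19 ester C–O bond; the C11=C12 and C11'=C12' alkenes (two Wittig reactions around a C10 dialdehyde); C8–C9 (Nozaki–Hiyama–Kishi); C6–C7 (Suzuki); and, inside the ε-ring, the C1'–C6' bond.
2. Feature used: C1' (the gem-dimethyl carbon) and C6' of the ε-ring are the two ends of a 1,5-diene in the open-chain form [C1'(Me)2=C2' and C5'(Me)=C6']. Protonation at C2' gives a tertiary C1' cation that C6' captures, and loss of H-4' from the tertiary C5' cation leaves the C4'=C5' alkene. That open-chain form is pseudoionone.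
3. Forward, ε-half: enzymatic cyclisation to (R)-α-ionone, enzymatic C3' hydroxylation, C15 phosphonium salt, Wittig reaction with the C10 dialdehyde to the C25 aldehyde, then the C25 phosphonium salt.
4. Forward, β-half and union: actinol → enol triflate → homologated aldehyde → coupling with 4-bromofuran-2(5H)-one. The butenolide ring fixes the 9E geometry and, as its lactol, delivers the C11 aldehyde and the free C19 hydroxyl in the last Wittig reaction. Then C19 acylation, C8 oxidation, desilylation.
5. Stereochemistry: C6' from the cyclase, C3' from the hydroxylase (trans to the side chain), C3 from (4R,6R)-actinol; E alkenes from Wittig reactions with thermal equilibration, 9E from the ring template.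

Key step: step 1

Assumption: (3E,5E)-pseudoionone and (4R,6R)-actinol are taken as commercial single isomers; the carbinol carbon C8 is carried as a mixture of epimers from step 12 until it becomes the ketone in step 16.

**Route**

Step 1
Reactants: 1 (3E,5E)-pseudoionone
Product: 2 (R)-α-ionone
Conditions: E. coli whole cells expressing a squalene–hopene cyclase variant (class two terpene cyclase, chosen by screening), citrate buffer pH 6.0, 2-hydroxypropyl-β-cyclodextrin, 30 °C
Reagents that add atoms: none
Why: Proposed new method: the active-site aspartic acid of the cyclase protonates C9 of the isopropylidene group of 1 (Markovnikov), and the tertiary C10 cation is captured by C5 of the 5,6-alkene held in a chair-like fold, which closes the six-membered carbocycle (cation–olefin cyclisation, 6-endo with respect to the 5,6-alkene) and leaves a tertiary ring cation at C6 that loses a C7 proton to give the endocyclic trisubstituted alkene. The closest known reactions are the phosphoric acid cyclisation of pseudoionone to racemic α-ionone, the monocyclisation of (E)-geranylacetone to γ-dihydroionone by squalene–hopene cyclase variants, and the same C1–C6 closure of open-chain end groups by carotenoid ε-cyclases. The only new stereocenter (ring C1 of 2, C6' of the target) is set by the enzyme pocket, which presents one enantiotopic face of the 5,6-alkene to the cation; the variant is selected for the (R) product. The step needs enantioface selection, proton loss toward the α-isomer and not the β- or γ-isomer, and exclusion of water capture; the first two should come from the fold and the position of the catalytic base next to C7, the last from the hydrophobic pocket. The (3E)-enone of 1 keeps the carbonyl oxygen out of reach of the ring cation, so no bicyclic enol ether can form.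

Step 2
Reactants: 2 (R)-α-ionone
Product: 3 (3R,6R)-3-hydroxy-α-ionone
Conditions: cytochrome P450 BM3 (CYP102A1) variant, NADP+ (cat.), glucose dehydrogenase, D-glucose, air, phosphate buffer pH 7.5, 25 °C
Reagents that add atoms: dioxygen, O=O
Why: Cytochrome P450 monooxygenase C–H hydroxylation (hydrogen abstraction, oxygen rebound), a known reaction of α-ionone, should take place at the ring allylic CH2 and deliver oxygen to the face opposite the side chain, which sets (R) at the carbinol carbon (trans to the side chain).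

Step 3
Reactants: 3 (3R,6R)-3-hydroxy-α-ionone
Product: 4 (3R,6R)-3-(tert-butyldimethylsilyloxy)-α-ionone
Conditions: TBSCl, imidazole, DMF, rt
Reagents that add atoms: tert-butyldimethylsilyl chloride (TBSCl), CC(C)(C)[Si](C)(C)Cl
Why: Standard silylation of the secondary allylic alcohol; the enone and both stereocenters are untouched.

Step 4
Reactants: 4 (3R,6R)-3-(tert-butyldimethylsilyloxy)-α-ionone
Product: 5 tertiary vinyl carbinol (both epimers at the carbinol carbon)
Conditions: CH2=CHMgBr, THF, −78 → 0 °C; aq. NH4Cl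
Reagents that add atoms: vinylmagnesium bromide, C=C[Mg]Br
Why: 1,2-Addition of the vinyl Grignard reagent to the methyl ketone (Grignard addition) gives the tertiary bis-allylic alcohol, whose new carbinol center is lost in step 5, so both epimers serve.

Step 5
Reactants: 5 tertiary vinyl carbinol
Product: 6 C15 dienylphosphonium bromide (2E,4E)
Conditions: PPh3·HBr, CH2Cl2, 0 °C → rt; crystallisation from EtOAc
Reagents that add atoms: triphenylphosphine hydrobromide, Br.c1ccc(cc1)P(c1ccccc1)c1ccccc1
Why: The acid ionises the tertiary doubly allylic alcohol to a pentadienyl cation that triphenylphosphine captures at the unhindered terminal carbon (allylic substitution with transposition, SN1/SN2'), which should give the conjugated (2E,4E) salt; any (2Z) isomer is removed by crystallisation.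

Step 6
Reactants: 6 C15 dienylphosphonium bromide; 7 (2E,4E,6E)-2,7-dimethylocta-2,4,6-trienedial (excess)
Product: 9 C25 hexaenal (all-E), via ylide 8 (not isolated)
Conditions: NaOMe, CH2Cl2/MeOH, 0 °C; then 7, 0 °C → rt; heptane, 80 °C, dark
Reagents that add atoms: none
Why: Wittig olefination of one formyl group of the dialdehyde by the semistabilised ylide forms the C11'=C12' bond, and the hindered (Z) isomer of this disubstituted alkene should isomerise to (E) on warming.

Step 7
Reactants: 9 C25 hexaenal
Product: 10 C25 hexaenol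
Conditions: NaBH4, THF/MeOH, 0 °C
Reagents that add atoms: none
Why: 1,2-Reduction of the conjugated aldehyde by NaBH4 gives the primary allylic alcohol without touching the polyene or the silyl ether.

Step 8
Reactants: 10 C25 hexaenol
Product: 11 C25 polyenylphosphonium bromide
Conditions: PPh3·HBr, CH2Cl2, 0 °C → rt, dark
Reagents that add atoms: triphenylphosphine hydrobromide, Br.c1ccc(cc1)P(c1ccccc1)c1ccccc1
Why: The polyenyl carbinol ionises under the mild acid and triphenylphosphine adds at the terminal carbon of the delocalised cation (the reaction type used for retinyl phosphonium salts), which gives the primary allylic phosphonium salt.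

Step 9
Reactants: 12 (4R,6R)-actinol
Product: 13 (4R,6R)-4-(tert-butyldimethylsilyloxy)-2,2,6-trimethylcyclohexanone
Conditions: TBSCl, imidazole, DMF, rt
Reagents that add atoms: tert-butyldimethylsilyl chloride (TBSCl), CC(C)(C)[Si](C)(C)Cl
Why: Standard silylation of the secondary alcohol; the ketone is untouched.

Step 10
Reactants: 13 silylated actinol
Product: 15 (4R)-enol triflate, via lithium enolate 14 (not isolated)
Conditions: LiN(iPr)2, THF, −78 → 0 °C; PhNTf2, −78 °C → rt
Reagents that add atoms: N-phenylbis(trifluoromethanesulfonimide) (PhNTf2), O=S(=O)(N(c1ccccc1)S(=O)(=O)C(F)(F)F)C(F)(F)F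
Why: Deprotonation at the only enolisable position gives the tetrasubstituted enolate, and its O-sulfonylation gives the enol triflate; the methyl-bearing stereocenter of 13 is removed on purpose and the carbinol center is untouched.

Step 11
Reactants: 15 (4R)-enol triflate; 16 (E)-2-ethoxyvinylboronic acid pinacol ester
Product: 18 (4R)-ring acetaldehyde, via dienol ether 17 (not isolated)
Conditions: Pd(PPh3)4 (cat.), K3PO4, dioxane/H2O, 80 °C; then aq. oxalic acid, THF, 0 °C → rt
Reagents that add atoms: water, O
Why: Suzuki–Miyaura coupling of the hindered enol triflate with the alkenylboronate gives a dienol ether, whose mild acid hydrolysis (protonation at the enol ether β-carbon, the twisted ring alkene staying in place) should give the β,γ-unsaturated aldehyde.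

Step 12
Reactants: 18 (4R)-ring acetaldehyde; 19 4-bromofuran-2(5H)-one
Product: 20 hydroxyalkyl butenolide (both C8 epimers)
Conditions: CrCl2, NiCl2 (cat.), DMF, rt
Reagents that add atoms: none
Why: Nozaki–Hiyama–Kishi coupling (nickel-catalysed activation of the β-bromobutenolide, transmetallation to chromium, addition to the enolisable aldehyde under non-basic conditions) forms the C8–C9 bond; the new carbinol center becomes a ketone in step 16, so both epimers serve.

Step 13
Reactants: 20 hydroxyalkyl butenolide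
Product: 21 lactol (mixture of stereoisomers)
Conditions: iBu2AlH, CH2Cl2, −78 °C; aq. potassium sodium tartrate (KNaC4H4O6), 0 °C; used at once
Reagents that add atoms: none
Why: iBu2AlH at −78 °C stops at the aluminium hemiacetal (partial reduction of a lactone to a lactol), which turns C11 into a masked aldehyde while the ring keeps C19–O and C11 cis on the C9=C10 bond.

Step 14
Reactants: 11 C25 polyenylphosphonium bromide; 21 lactol
Product: 23 (3R,3'R,6'R)-3,3'-bis(tert-butyldimethylsilyloxy)-7,8-dihydro-β,ε-carotene-8,19-diol (all-E; both C8 epimers), via ylide 22 (not isolated)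
Conditions: NaOMe, CH2Cl2/MeOH, 0 °C → rt, dark; then EtOAc, 60 °C
Reagents that add atoms: none
Why: Wittig olefination of a lactol: under base the lactol opens to the (Z)-4-oxido-enal, which the C25 ylide olefinates to form the C11=C12 bond and set free the C19 hydroxyl; the hindered (11Z) isomer should isomerise to (11E) on gentle heating while the trisubstituted C9=C10 bond keeps the geometry fixed by the former ring.

Step 15
Reactants: 23 C40 8,19-diol; 24 (2E)-oct-2-enoic acid
Product: 25 C40 19-octenoate 8-ol
Conditions: EDC·HCl, DMAP (cat.), CH2Cl2, −20 → 0 °C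
Reagents that add atoms: none
Why: Carbodiimide esterification with DMAP catalysis (Steglich esterification) at low temperature should acylate the unhindered primary allylic C19 hydroxyl in preference to the secondary C8 hydroxyl, which is flanked by the ring CH2 group and the trisubstituted alkene.

Step 16
Reactants: 25 C40 19-octenoate 8-ol
Product: 26 bis-silyl ether of the target
Conditions: MnO2 (activated, excess), CH2Cl2, rt, dark
Reagents that add atoms: none
Why: MnO2 oxidises the allylic C8 carbinol, which is conjugated with the polyene, to the ketone (allylic alcohol oxidation); both C8 epimers converge and the two ring carbinols are shielded as silyl ethers.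

Step 17
Reactants: 26 bis-silyl ether of the target
Product: 27 CNP0344057.1
Conditions: Et3N·3HF, THF, rt, dark
Reagents that add atoms: none
Why: Fluoride-mediated cleavage of both silyl ethers under buffered, weakly acidic conditions should leave the allylic ester, the acid-sensitive allylic C3' alcohol and the polyene intact and give the target.

**Compound list**

1 | (3E,5E)-pseudoionone, (3E,5E)-6,10-dimethylundeca-3,5,9-trien-2-one | CC(=O)/C=C/C=C(C)/CCC=C(C)C | starting material
2 | (R)-α-ionone, (3E)-4-[(1R)-2,6,6-trimethylcyclohex-2-en-1-yl]but-3-en-2-one | CC(=O)/C=C/[C@H]1C(C)=CCCC1(C)C | intermediate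
3 | (3R,6R)-3-hydroxy-α-ionone, (3E)-4-[(1R,4R)-4-hydroxy-2,6,6-trimethylcyclohex-2-en-1-yl]but-3-en-2-one | CC(=O)/C=C/[C@H]1C(C)=C[C@H](O)CC1(C)C | intermediate
4 | (3E)-4-[(1R,4R)-4-(tert-butyldimethylsilyloxy)-2,6,6-trimethylcyclohex-2-en-1-yl]but-3-en-2-one | CC(=O)/C=C/[C@H]1C(C)=C[C@H](O[Si](C)(C)C(C)(C)C)CC1(C)C | intermediate
5 | (1E)-1-[(1R,4R)-4-(tert-butyldimethylsilyloxy)-2,6,6-trimethylcyclohex-2-en-1-yl]-3-methylpenta-1,4-dien-3-ol, both C3 epimers | C=CC(C)(O)/C=C/[C@H]1C(C)=C[C@H](O[Si](C)(C)C(C)(C)C)CC1(C)C | intermediate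
6 | [(2E,4E)-5-[(1R,4R)-4-(tert-butyldimethylsilyloxy)-2,6,6-trimethylcyclohex-2-en-1-yl]-3-methylpenta-2,4-dien-1-yl]triphenylphosphonium bromide | [Br-].C(/C=C(C)/C=C/[C@H]1C(C)=C[C@H](O[Si](C)(C)C(C)(C)C)CC1(C)C)[P+](c1ccccc1)(c1ccccc1)c1ccccc1 | intermediate
7 | (2E,4E,6E)-2,7-dimethylocta-2,4,6-trienedial | O=C/C(C)=C/C=C/C=C(C)/C=O | starting material
8 | triphenylphosphonium ylide of 6 | C(=P(c1ccccc1)(c1ccccc1)c1ccccc1)/C=C(C)/C=C/[C@H]1C(C)=C[C@H](O[Si](C)(C)C(C)(C)C)CC1(C)C | intermediate
9 | (2E,4E,6E,8E,10E,12E)-13-[(1R,4R)-4-(tert-butyldimethylsilyloxy)-2,6,6-trimethylcyclohex-2-en-1-yl]-2,7,11-trimethyltrideca-2,4,6,8,10,12-hexaenal | O=C/C(C)=C/C=C/C=C(C)/C=C/C=C(C)/C=C/[C@H]1C(C)=C[C@H](O[Si](C)(C)C(C)(C)C)CC1(C)C | intermediate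
10 | (2E,4E,6E,8E,10E,12E)-13-[(1R,4R)-4-(tert-butyldimethylsilyloxy)-2,6,6-trimethylcyclohex-2-en-1-yl]-2,7,11-trimethyltrideca-2,4,6,8,10,12-hexaen-1-ol | OC/C(C)=C/C=C/C=C(C)/C=C/C=C(C)/C=C/[C@H]1C(C)=C[C@H](O[Si](C)(C)C(C)(C)C)CC1(C)C | intermediate
11 | triphenylphosphonium bromide derived from 10 (phosphorus on C1 of the hexaene chain) | [Br-].C(/C(C)=C/C=C/C=C(C)/C=C/C=C(C)/C=C/[C@H]1C(C)=C[C@H](O[Si](C)(C)C(C)(C)C)CC1(C)C)[P+](c1ccccc1)(c1ccccc1)c1ccccc1 | intermediate
12 | (4R,6R)-actinol, (4R,6R)-4-hydroxy-2,2,6-trimethylcyclohexanone | CC1(C)C[C@H](O)C[C@@H](C)C1=O | starting material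
13 | (4R,6R)-4-(tert-butyldimethylsilyloxy)-2,2,6-trimethylcyclohexanone | CC1(C)C[C@H](O[Si](C)(C)C(C)(C)C)C[C@@H](C)C1=O | intermediate
14 | lithium (4R)-4-(tert-butyldimethylsilyloxy)-2,6,6-trimethylcyclohex-1-en-1-olate | [Li]OC1=C(C)C[C@@H](O[Si](C)(C)C(C)(C)C)CC1(C)C | intermediate
15 | (4R)-4-(tert-butyldimethylsilyloxy)-2,6,6-trimethylcyclohex-1-en-1-yl trifluoromethanesulfonate | FC(F)(F)S(=O)(=O)OC1=C(C)C[C@@H](O[Si](C)(C)C(C)(C)C)CC1(C)C | intermediate
16 | (E)-2-(2-ethoxyvinyl)-4,4,5,5-tetramethyl-1,3,2-dioxaborolane | CCO/C=C/B1OC(C)(C)C(C)(C)O1 | starting material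
17 | tert-butyl{[(1R)-4-[(E)-2-ethoxyvinyl]-3,5,5-trimethylcyclohex-3-en-1-yl]oxy}dimethylsilane | CCO/C=C/C1=C(C)C[C@@H](O[Si](C)(C)C(C)(C)C)CC1(C)C | intermediate
18 | 2-[(4R)-4-(tert-butyldimethylsilyloxy)-2,6,6-trimethylcyclohex-1-en-1-yl]acetaldehyde | O=CCC1=C(C)C[C@@H](O[Si](C)(C)C(C)(C)C)CC1(C)C | intermediate
19 | 4-bromofuran-2(5H)-one | O=C1C=C(Br)CO1 | starting material
20 | 4-{1-hydroxy-2-[(4R)-4-(tert-butyldimethylsilyloxy)-2,6,6-trimethylcyclohex-1-en-1-yl]ethyl}furan-2(5H)-one, both carbinol epimers | O=C1C=C(CO1)C(O)CC2=C(C)C[C@@H](O[Si](C)(C)C(C)(C)C)CC2(C)C | intermediate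
21 | 4-{1-hydroxy-2-[(4R)-4-(tert-butyldimethylsilyloxy)-2,6,6-trimethylcyclohex-1-en-1-yl]ethyl}-2,5-dihydrofuran-2-ol, mixture of stereoisomers | OC1C=C(CO1)C(O)CC2=C(C)C[C@@H](O[Si](C)(C)C(C)(C)C)CC2(C)C | intermediate
22 | triphenylphosphonium ylide of 11 | C(=P(c1ccccc1)(c1ccccc1)c1ccccc1)/C(C)=C/C=C/C=C(C)/C=C/C=C(C)/C=C/[C@H]1C(C)=C[C@H](O[Si](C)(C)C(C)(C)C)CC1(C)C | intermediate
23 | (3R,3'R,6'R)-3,3'-bis(tert-butyldimethylsilyloxy)-7,8-dihydro-β,ε-carotene-8,19-diol, all-E, both C8 epimers | OC\C(=C/C=C/C(C)=C/C=C/C=C(C)/C=C/C=C(C)/C=C/[C@H]1C(C)=C[C@H](O[Si](C)(C)C(C)(C)C)CC1(C)C)C(O)CC1=C(C)C[C@@H](O[Si](C)(C)C(C)(C)C)CC1(C)C | intermediate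
24 | (2E)-oct-2-enoic acid | CCCCC/C=C/C(=O)O | starting material
25 | 19-[(2E)-oct-2-enoate] of 23 (8-hydroxy, both C8 epimers) | CCCCC/C=C/C(=O)OC\C(=C/C=C/C(C)=C/C=C/C=C(C)/C=C/C=C(C)/C=C/[C@H]1C(C)=C[C@H](O[Si](C)(C)C(C)(C)C)CC1(C)C)C(O)CC1=C(C)C[C@@H](O[Si](C)(C)C(C)(C)C)CC1(C)C | intermediate
26 | (3R,3'R,6'R)-3,3'-bis(tert-butyldimethylsilyloxy)-19-hydroxy-7,8-dihydro-β,ε-caroten-8-one 19-[(2E)-oct-2-enoate] | CCCCC/C=C/C(=O)OC\C(=C/C=C/C(C)=C/C=C/C=C(C)/C=C/C=C(C)/C=C/[C@H]1C(C)=C[C@H](O[Si](C)(C)C(C)(C)C)CC1(C)C)C(=O)CC1=C(C)C[C@@H](O[Si](C)(C)C(C)(C)C)CC1(C)C | intermediate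
27 | CNP0344057.1, (3R,3'R,6'R)-3,19,3'-trihydroxy-7,8-dihydro-β,ε-caroten-8-one 19-[(2E)-oct-2-enoate] | CCCCC/C=C/C(=O)OC\C(=C/C=C/C(C)=C/C=C/C=C(C)/C=C/C=C(C)/C=C/[C@H]1C(C)=C[C@H](O)CC1(C)C)C(=O)CC1=C(C)C[C@@H](O)CC1(C)C | target

**Step count and risks**

Total step count: 17. Longest linear sequence: 12 steps (steps 1–8, then 14–17).

Steps most likely to fail:

1. Step 1. The electron-poor dienone may not be turned over in the cyclase pocket, the enantioface selection may be poor, or the ring cation may lose a proton toward the β- or γ-isomer. The fallback sets out from 1 and comes back to the route at 3. Brønsted acid cyclisation (85% H3PO4, toluene, 80 °C) should give racemic α-ionone F1. The monooxygenase conditions of step 2 applied to F1 should hydroxylate each enantiomer trans to its side chain and give 3 together with its enantiomer, (3S,6S)-3-hydroxy-α-ionone F2. Lipase-catalysed acyl transfer (Pseudomonas fluorescens lipase, vinyl acetate, tert-butyl methyl ether, rt; enzymatic kinetic resolution) should acetylate only the (3R) alcohol to (3R,6R)-3-acetoxy-α-ionone F3, which is separated from unreacted F2 by chromatography. K2CO3 in MeOH at 0 °C then gives 3.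

2. Step 14. Lactol 21 may dehydrate to a furan before it opens, and the oxido-enal may be olefinated only slowly by the delocalised ylide. The fallback sets out from 20 and comes back at 23. Excess iBu2AlH (CH2Cl2, −78 → 0 °C) reduces the lactone fully to the cis-enetriol F4. 2,2-Dimethoxypropane with PPTS in CH2Cl2 ties the 1,3-related C8 and C19 hydroxyls into the six-membered acetonide alcohol F5 and leaves the C11 hydroxyl free. MnO2 in CH2Cl2 gives the open-chain acetonide enal F6, which cannot close to a lactol or aromatise. Wittig reaction with ylide 22 (from 11 and NaOMe) followed by thermal equilibration gives the C40 acetonide F7. PPTS in MeOH at rt removes the acetonide and returns 23.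

3. Step 15. The carbodiimide acylation may discriminate poorly between the primary C19 and the secondary C8 hydroxyl, and the acyl group may migrate from O19 to O8. The fallback sets out from 23 and comes back at 25. Bu2SnO in MeOH at 60 °C, then evaporation, gives the six-membered dibutylstannylene acetal F8 of the 8,19-diol. (2E)-Oct-2-enoyl chloride F9, made from 24 with oxalyl chloride and catalytic DMF, in THF at 0 °C should acylate the primary oxygen of the tin acetal and give 25 after aqueous work-up.

Further compounds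
F1 | step 1 | racemic α-ionone | CC(=O)/C=C/C1C(C)=CCCC1(C)C
F2 | step 1 | (3S,6S)-3-hydroxy-α-ionone | CC(=O)/C=C/[C@@H]1C(C)=C[C@@H](O)CC1(C)C
F3 | step 1 | (3R,6R)-3-acetoxy-α-ionone | CC(=O)/C=C/[C@H]1C(C)=C[C@H](OC(C)=O)CC1(C)C
F4 | step 14 | (2E)-2-{1-hydroxy-2-[(4R)-4-(tert-butyldimethylsilyloxy)-2,6,6-trimethylcyclohex-1-en-1-yl]ethyl}but-2-ene-1,4-diol (the two CH2OH groups cis) | OC/C=C(\CO)C(O)CC1=C(C)C[C@@H](O[Si](C)(C)C(C)(C)C)CC1(C)C
F5 | step 14 | 8,19-acetonide alcohol, 2-(2,2-dimethyl-1,3-dioxan-5-ylidene)ethanol carrying the ring-CH2 group at C4 of the dioxane | OC/C=C1\COC(C)(C)OC1CC2=C(C)C[C@@H](O[Si](C)(C)C(C)(C)C)CC2(C)C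
F6 | step 14 | 8,19-acetonide enal | O=C/C=C1\COC(C)(C)OC1CC2=C(C)C[C@@H](O[Si](C)(C)C(C)(C)C)CC2(C)C
F7 | step 14 | 8,19-acetonide of 23 | CC1(C)OC\C(=C/C=C/C(C)=C/C=C/C=C(C)/C=C/C=C(C)/C=C/[C@H]2C(C)=C[C@H](O[Si](C)(C)C(C)(C)C)CC2(C)C)C(O1)CC3=C(C)C[C@@H](O[Si](C)(C)C(C)(C)C)CC3(C)C
F8 | step 15 | 8,19-O-dibutylstannylene acetal of 23 | CCCC[Sn]1(CCCC)OC\C(=C/C=C/C(C)=C/C=C/C=C(C)/C=C/C=C(C)/C=C/[C@H]2C(C)=C[C@H](O[Si](C)(C)C(C)(C)C)CC2(C)C)C(O1)CC3=C(C)C[C@@H](O[Si](C)(C)C(C)(C)C)CC3(C)C
F9 | step 15 | (2E)-oct-2-enoyl chloride | CCCCC/C=C/C(Cl)=O
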